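The readings are calculated for an exercise.

**Slow flasks.** Slowness is what I look at first: in the epsilon run 33.8 % of the starting material still stands at 80.0 s, and homo product is still climbing, so flasks stopped at 120 s are read in motion and not at an end.

| flask | starting material | partner | protic impurity | remark | time |
|---|---|---|---|---|---|
| epsilon | 1 M | 1.5 M | 0.50 M | run made earlier |  |
| beta | 1 M | 3 M | 0.50 M | run made earlier |  |
| spring | 1.0 M | 1.10 M | 0.500 M |  | 2.0 min |
| winter | 1.0 M | 1.40 M | 0.500 M |  | 2.0 min |
| dawn | 1.0 M | 1.90 M | 0.500 M |  | 2.0 min |

| run | time / s | open intermediate / % | homo product / % | target / % | starting material / % |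
|---|---|---|---|---|---|
| epsilon | 15.0 | 18.1 | 5.5 | 0 | 71.7 |
| epsilon | 30.0 | 18.0 | 18.9 | 1.8 | 59.6 |
| epsilon | 50.0 | 16.4 | 33.7 | 3.0 | 44.8 |
| epsilon | 60.0 | 15.9 | 41.6 | 4.9 | 38.1 |
| epsilon | 80.0 | 13.1 | 47.4 | 6.0 | 33.8 |
| beta | 10.0 | 15.7 | 3.5 | 0.9 | 82.0 |
| beta | 12.0 | 16.1 | 4.0 | 0 | 78.3 |
| beta | 25.0 | 20.2 | 14.7 | 2.8 | 64.1 |
| beta | 40.0 | 16.4 | 22.9 | 3.8 | 51.1 |
| beta | 80.0 | 8.8 | 42.3 | 10.7 | 29.1 |

(each reading ± 1 percentage point)

- a species is counted by the starting material in it: one homo product counts as two

- which of these there is most of at the end, counted by the starting material in it, spring (target / homo product / open intermediate / starting material)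
- which of these there is most of at the end, counted by the starting material in it, winter (target / homo product / open intermediate / starting material)
- which of these there is most of at the end, counted by the starting material in it, dawn (target / homo product / open intermediate / starting material)
- final amount of the leader among these, as a percentage of the starting material charged, in spring
- final amount of the leader among these, as a percentage of the starting material charged, in winter
- final amount of the leader among these, as a percentage of the starting material charged, in dawn

**What matters.** I go through the settings by what an error in each costs. The charges of starting material and protic impurity in the asked flasks are those of the runs, 1.0 M and 0.500 M against 1 M and 0.50 M, so I need no number for them. Partner counts: in the readings, going from 1.5 M to 3 M lowers homo product at 80.0 s by 5.1 percentage points, which scaled to the span from spring to dawn is 2.7 points. Time counts for more, since the epsilon run gains 5.8 points of homo product between 60.0 s and 80.0 s. So the number to know well is how far the clock has run.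

**Counting turnovers.** From the epsilon run, nearest in partner, I read h, the apparent half-life of starting material averaged up to its last reading, as 51.1 s. Then N, the number of turnovers, the asked time divided by h, is 2.35, and one half raised to the power N leaves 19.7 % of the starting material. Homo product holds 71.6 % of what was spent in that reading, so I expect about 57.5 % at the partner of the epsilon run, with spring above and dawn below, and homo product leading.

The forecast gives homo product in spring, homo product in winter and homo product in dawn, at 58 %, 56.5 % and 54.5 %: “Homo leads in all three”.

**The flask.** Homo product leads in spring, winter and dawn, at 60.0 %, 58.1 % and 55.0 %, and the steps behind it are these.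

    target → over-reaction product (k = 0.0136 s⁻¹)
    2 open intermediate → homo product (k = 0.115 M⁻¹ s⁻¹)
    2 starting material → self-condensation product (k = 3.33 × 10⁻⁶ M⁻¹ s⁻¹)
    partner + protic impurity → quenched reagent (k = 0.0337 M⁻¹ s⁻¹)
    open intermediate + second intermediate → target (k = 0.0599 M⁻¹ s⁻¹)
    partner → second intermediate (k = 0.00322 s⁻¹)
    starting material ⇌ open intermediate (K = 0.710, k = 0.0251 s⁻¹)

Against 47.5 % of homo product for the epsilon run at the time of its last reading, without the scatter, moving partner to spring's gives 49.0 %, and moving the time to spring's gives 57.5 %. Spring's 2.35 turnovers left me 19.7 % of starting material, and spring holds 21.3 %. The flask of winter's recipe stopped at 30 s counts 0.587 turnovers, which leaves 66.6 % by my count, and it holds 59.6 % of starting material against 19.5 % of homo product.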